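**Plan**
- Retrosynthesis cuts the ring B–ring C ester C–O bond first, then four C–C bonds of ring B (C5'–C6', C2'–C3', C4'–C5', C1'–C2'). This leaves an acyclic diazo ketone that already carries the ring A aryl ester, plus (triisopropylsilyloxy)ethyne. The ring A–ring B ester C–O bond and the enoate C=C are cut last, at a bromoacetyl stage.
- Forward: methyl orsellinate gives the ring A phenol, which is converted to its bromoacetate, the phosphonium salt, the Wittig enone with butane-2,3-dione, and the diazo ketone. The ynol silyl ether is made from tetrahydrofuran and the silyl triflate.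
- Ring B is then built in one photochemical/thermal cascade. The feature that allows this is ring B itself: the C2' oxygen next to the ester-bearing C1' must end as a free phenol and the C4' oxygen must be acylated, and the two come from different reagents (ketene carbonyl gives C2'–OH, ynol oxygen gives C4'–OSi).
- Desilylation, esterification of the unchelated 4'-OH with ring C as its dibenzyl ether acid, and hydrogenolysis complete the tridepside.
- The target has no stereocentre. The only stereochemical element is the E enoate from the Wittig step, which places H inside and the ester outside in the closing triene.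

Key step: step 11

Assumption: (triisopropylsilyloxy)ethyne is treated as not purchasable and is prepared in steps 7 to 9.

**Step 1**
Reactants: 1 methyl orsellinate (methyl 2,4-dihydroxy-6-methylbenzoate)
Product: 2 methyl 4-(benzyloxy)-2-hydroxy-6-methylbenzoate
Conditions: BnBr (1.05 equiv), K2CO3 (1.2 equiv), acetone, reflux
Reagents that add atoms: benzyl bromide, BrCc1ccccc1
Why: Williamson etherification; the 2-OH is hydrogen-bonded to the ester carbonyl, so one equivalent of halide should alkylate only the more acidic, free 4-OH.

**Step 2**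
Reactants: 2 methyl 4-(benzyloxy)-2-hydroxy-6-methylbenzoate
Product: 3 methyl 4-(benzyloxy)-2-methoxy-6-methylbenzoate
Conditions: MeI (3 equiv), K2CO3 (3 equiv), DMF, 50 °C
Reagents that add atoms: iodomethane, CI
Why: Williamson methylation of the chelated phenol, which should go to completion in a polar aprotic solvent with excess reagent.

**Step 3**
Reactants: 3 methyl 4-(benzyloxy)-2-methoxy-6-methylbenzoate
Product: 4 methyl 4-hydroxy-2-methoxy-6-methylbenzoate
Conditions: H2 (1 atm), 10% Pd/C, EtOAc, 25 °C
Reagents that add atoms: none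
Why: Catalytic hydrogenolysis of the benzyl aryl ether, to which the methyl ester and methyl ether are inert.

**Step 4**
Reactants: 4 methyl 4-hydroxy-2-methoxy-6-methylbenzoate; 5 bromoacetyl bromide
Product: 6 methyl 4-[(bromoacetyl)oxy]-2-methoxy-6-methylbenzoate
Conditions: pyridine (1.2 equiv), CH2Cl2, −10 to 0 °C
Reagents that add atoms: none
Why: O-acylation of a phenol by an acyl bromide, which is far more electrophilic than the alkyl bromide; the ring A–ring B ester bond is thus made on an unhindered two-carbon acyl unit before ring B exists.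

**Step 5**
Reactants: 6 methyl 4-[(bromoacetyl)oxy]-2-methoxy-6-methylbenzoate
Product: 7 {2-[3-methoxy-4-(methoxycarbonyl)-5-methylphenoxy]-2-oxoethyl}triphenylphosphonium bromide
Conditions: PPh3 (1.05 equiv), toluene, 25 °C; salt collected by filtration
Reagents that add atoms: triphenylphosphine, c1ccc(cc1)P(c1ccccc1)c1ccccc1
Why: SN2 quaternisation of the phosphine by the activated alpha-bromo ester; the salt should precipitate free of phosphine.

**Step 6**
Reactants: 7 {2-[3-methoxy-4-(methoxycarbonyl)-5-methylphenoxy]-2-oxoethyl}triphenylphosphonium bromide; 8 butane-2,3-dione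
Product: 10 3-methoxy-4-(methoxycarbonyl)-5-methylphenyl (2E)-3-methyl-4-oxopent-2-enoate, via phosphorane 9 (not isolated)
Conditions: Et3N (1.0 equiv), CH2Cl2, 0 °C; then 8 (3 equiv), 25 °C
Reagents that add atoms: none
Why: Wittig olefination with a stabilised ylide; the activated 1,2-diketone reacts at one carbonyl (excess diketone suppresses a second olefination) and reversible addition of the stabilised ylide should favour the E enoate with the ester trans to the acetyl group.

**Step 7**
Reactants: 11 tetrahydrofuran; 12 triisopropylsilyl trifluoromethanesulfonate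
Product: 14 (ethenyloxy)triisopropylsilane, via lithium ethenolate 13 (not isolated)
Conditions: n-BuLi (1.0 equiv), THF (solvent and reactant), 25 °C, 16 h; then 12 (0.9 equiv), −78 to 0 °C
Reagents that add atoms: none
Why: Alpha-lithiation of tetrahydrofuran and [3+2] cycloreversion release ethene and the lithium enolate of acetaldehyde, which the hard silyl triflate silylates on oxygen.

**Step 8**
Reactants: 14 (ethenyloxy)triisopropylsilane
Product: 16 {[(Z)-2-bromoethenyl]oxy}triisopropylsilane, via dibromide 15 (not isolated)
Conditions: Br2 (1.0 equiv), CH2Cl2, −78 °C; then Et3N (1.5 equiv), −78 to 25 °C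
Reagents that add atoms: bromine, BrBr
Why: Bromine addition to the enol ether followed by amine-mediated dehydrobromination, in which the activated bromide on the oxygenated carbon is lost, as in the known bromination–elimination of alkyl and trimethylsilyl vinyl ethers; the bulky silyl group should resist attack of bromide at silicon, and any E isomer converges in step 9.

**Step 9**
Reactants: 16 {[(Z)-2-bromoethenyl]oxy}triisopropylsilane
Product: 18 (triisopropylsilyloxy)ethyne, via lithium alkynide 17 (not isolated)
Conditions: LiN(i-Pr)2 (2.2 equiv), THF, −78 °C; H2O quench at −78 °C; distillation at reduced pressure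
Reagents that add atoms: none
Why: Anti E2 dehydrobromination (the H on the oxygenated carbon is trans to Br in the Z isomer), as in the classical preparation of alkynyl ethers from 2-bromovinyl ethers; the second equivalent of amide deprotonates the alkyne and water returns it.

**Step 10**
Reactants: 10 3-methoxy-4-(methoxycarbonyl)-5-methylphenyl (2E)-3-methyl-4-oxopent-2-enoate
Product: 20 3-methoxy-4-(methoxycarbonyl)-5-methylphenyl (2E)-5-diazo-3-methyl-4-oxopent-2-enoate, via trifluoroacetyl diketone 19 (not isolated)
Conditions: LiN(SiMe3)2 (1.1 equiv), THF, −78 °C; CF3CO2CH2CF3 (1.2 equiv), −78 °C; then MeSO2N3 (1.5 equiv), Et3N (1.5 equiv), H2O (1 equiv), MeCN, 25 °C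
Reagents that add atoms: methanesulfonyl azide, CS(=O)(=O)N=[N+]=[N-]; 2,2,2-trifluoroethyl trifluoroacetate, O=C(OCC(F)(F)F)C(F)(F)F (its atoms stay in 19 only)
Why: Detrifluoroacetylative diazo transfer (a deacylative Regitz-type diazo transfer made for alpha,beta-unsaturated methyl ketones): kinetic enolisation of the acetyl methyl at −78 °C and Claisen trifluoroacetylation give a 1,3-diketone acidic enough for diazo transfer under amine base, the trifluoroacetyl group leaves as the sulfonamide, and the E geometry keeps the enolate away from the aryl ester.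

**Step 11**
Reactants: 20 3-methoxy-4-(methoxycarbonyl)-5-methylphenyl (2E)-5-diazo-3-methyl-4-oxopent-2-enoate; 18 (triisopropylsilyloxy)ethyne
Product: 24 methyl 4-{[2-hydroxy-6-methyl-4-(triisopropylsilyloxy)benzoyl]oxy}-2-methoxy-6-methylbenzoate, via vinylketene 21 (not isolated), via cyclobutenone 22 (not isolated), via dienylketene 23 (not isolated)
Conditions: 18 (2.5 equiv), degassed ClCH2CH2Cl (0.05 M), hν (medium-pressure Hg lamp, Pyrex filter, >300 nm), 25 °C; then 80 °C in the dark
Reagents that add atoms: none
Why: Excitation of the diazo ketone expels N2 and the alkenyl group shifts (photochemical Wolff rearrangement, forming C5'–C6') to vinylketene 21, whose ketene C=C adds to the ynol ether in a [2+2] step (C2'–C3' between the ketene carbonyl carbon and the nucleophilic CH terminus, C4'–C5' between the ketene alpha carbon and the oxygenated alkyne carbon) to give 22. Reversible 4-pi electrocyclic opening of 22 gives dienylketene 23, and ring B closes by a thermal disrotatory 6-pi electrocyclisation that forms C1'–C2', followed by tautomerisation of the cyclohexadienone to the phenol. The closest known reaction is the Danheiser benzannulation in its photochemical Wolff form, in which alpha,beta-unsaturated diazo ketones and siloxyalkynes give resorcinol monosilyl ethers; here the substrate additionally carries an aryl ester on the alkene terminus. No stereocentre survives, since the sp3 carbon of 22 is planarised on ring opening. The step needs regioselectivity in the [2+2] addition, which the polarisation of the ynol ether secures, and a triene able to close, which the E enoate secures by placing H inside and the ester outside and by keeping the ester carbonyl away from the ketene. It also needs selective excitation of the conjugated diazo ketone over the aryl ester, which the Pyrex cut-off should provide, and it delivers the ketene carbonyl as the chelated C2' phenol and the ynol oxygen as the C4' silyl ether, so the two oxygens of ring B are differentiated from the outset.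

**Step 12**
Reactants: 24 methyl 4-{[2-hydroxy-6-methyl-4-(triisopropylsilyloxy)benzoyl]oxy}-2-methoxy-6-methylbenzoate
Product: 25 methyl 4-[(2,4-dihydroxy-6-methylbenzoyl)oxy]-2-methoxy-6-methylbenzoate
Conditions: Bu4NF (1.1 equiv), AcOH (1.2 equiv), THF, 0 °C
Reagents that add atoms: none
Why: Fluoride-induced cleavage of the aryl silyl ether; the acetic acid buffer should protect the aryl ester from basic fluoride and phenoxide.

**Step 13**
Reactants: 1 methyl orsellinate
Product: 26 methyl 2,4-bis(benzyloxy)-6-methylbenzoate
Conditions: BnBr (2.5 equiv), K2CO3 (3 equiv), DMF, 70 °C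
Reagents that add atoms: benzyl bromide, BrCc1ccccc1
Why: Exhaustive Williamson benzylation of both phenols under forcing conditions.

**Step 14**
Reactants: 26 methyl 2,4-bis(benzyloxy)-6-methylbenzoate
Product: 27 2,4-bis(benzyloxy)-6-methylbenzoic acid
Conditions: KOH (5 equiv), DMSO–H2O (4:1), 90 °C; then aq. HCl to pH 2
Reagents that add atoms: potassium hydroxide, [K+].[OH-]
Why: Saponification of the doubly ortho-substituted ester, which needs hot hydroxide in DMSO; the benzyl ethers are stable to base.

**Step 15**
Reactants: 25 methyl 4-[(2,4-dihydroxy-6-methylbenzoyl)oxy]-2-methoxy-6-methylbenzoate; 27 2,4-bis(benzyloxy)-6-methylbenzoic acid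
Product: 28 methyl 4-[(4-{[2,4-bis(benzyloxy)-6-methylbenzoyl]oxy}-2-hydroxy-6-methylbenzoyl)oxy]-2-methoxy-6-methylbenzoate
Conditions: DCC (1.2 equiv), DMAP (0.1 equiv), CH2Cl2, 0 to 25 °C
Reagents that add atoms: none
Why: Steglich esterification, as used in classical depside synthesis; the 4'-OH is free and nucleophilic while the 2'-OH is deactivated by its hydrogen bond to the ring B ester carbonyl, so acylation should occur only at O-4'.

**Step 16**
Reactants: 28 methyl 4-[(4-{[2,4-bis(benzyloxy)-6-methylbenzoyl]oxy}-2-hydroxy-6-methylbenzoyl)oxy]-2-methoxy-6-methylbenzoate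
Product: 29 methyl 4-({4-[(2,4-dihydroxy-6-methylbenzoyl)oxy]-2-hydroxy-6-methylbenzoyl}oxy)-2-methoxy-6-methylbenzoate (target)
Conditions: H2 (1 atm), 10% Pd/C, EtOAc, 25 °C
Reagents that add atoms: none
Why: Hydrogenolysis of the two benzyl aryl ethers under neutral conditions, which leaves both aryl esters and the methyl ester intact.

**Compound list**
1 | methyl orsellinate (methyl 2,4-dihydroxy-6-methylbenzoate) | COC(=O)c1c(C)cc(O)cc1O | starting material
2 | methyl 4-(benzyloxy)-2-hydroxy-6-methylbenzoate | COC(=O)c1c(C)cc(OCc2ccccc2)cc1O | intermediate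
3 | methyl 4-(benzyloxy)-2-methoxy-6-methylbenzoate | COC(=O)c1c(C)cc(OCc2ccccc2)cc1OC | intermediate
4 | methyl 4-hydroxy-2-methoxy-6-methylbenzoate | COC(=O)c1c(C)cc(O)cc1OC | intermediate
5 | bromoacetyl bromide | BrCC(Br)=O | starting material
6 | methyl 4-[(bromoacetyl)oxy]-2-methoxy-6-methylbenzoate | COC(=O)c1c(C)cc(OC(=O)CBr)cc1OC | intermediate
7 | {2-[3-methoxy-4-(methoxycarbonyl)-5-methylphenoxy]-2-oxoethyl}triphenylphosphonium bromide | COC(=O)c1c(C)cc(OC(=O)C[P+](c2ccccc2)(c2ccccc2)c2ccccc2)cc1OC.[Br-] | intermediate
8 | butane-2,3-dione | CC(=O)C(C)=O | starting material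
9 | 3-methoxy-4-(methoxycarbonyl)-5-methylphenyl (triphenylphosphoranylidene)acetate | COC(=O)c1c(C)cc(OC(=O)C=P(c2ccccc2)(c2ccccc2)c2ccccc2)cc1OC | intermediate
10 | 3-methoxy-4-(methoxycarbonyl)-5-methylphenyl (2E)-3-methyl-4-oxopent-2-enoate | COC(=O)c1c(C)cc(OC(=O)/C=C(\C)C(C)=O)cc1OC | intermediate
11 | tetrahydrofuran | C1CCOC1 | starting material
12 | triisopropylsilyl trifluoromethanesulfonate | CC(C)[Si](OS(=O)(=O)C(F)(F)F)(C(C)C)C(C)C | starting material
13 | lithium ethenolate | [Li+].[O-]C=C | intermediate
14 | (ethenyloxy)triisopropylsilane | C=CO[Si](C(C)C)(C(C)C)C(C)C | intermediate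
15 | (1,2-dibromoethoxy)triisopropylsilane | BrCC(Br)O[Si](C(C)C)(C(C)C)C(C)C | intermediate
16 | {[(Z)-2-bromoethenyl]oxy}triisopropylsilane | Br/C=C\O[Si](C(C)C)(C(C)C)C(C)C | intermediate
17 | lithium (triisopropylsilyloxy)ethynide | [Li+].[C-]#CO[Si](C(C)C)(C(C)C)C(C)C | intermediate
18 | (triisopropylsilyloxy)ethyne | C#CO[Si](C(C)C)(C(C)C)C(C)C | intermediate
19 | 3-methoxy-4-(methoxycarbonyl)-5-methylphenyl (2E)-7,7,7-trifluoro-3-methyl-4,6-dioxohept-2-enoate | COC(=O)c1c(C)cc(OC(=O)/C=C(\C)C(=O)CC(=O)C(F)(F)F)cc1OC | intermediate
20 | 3-methoxy-4-(methoxycarbonyl)-5-methylphenyl (2E)-5-diazo-3-methyl-4-oxopent-2-enoate | COC(=O)c1c(C)cc(OC(=O)/C=C(\C)C(=O)C=[N+]=[N-])cc1OC | intermediate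
21 | 3-methoxy-4-(methoxycarbonyl)-5-methylphenyl (2E)-3-methyl-5-oxopenta-2,4-dienoate | COC(=O)c1c(C)cc(OC(=O)/C=C(\C)C=C=O)cc1OC | intermediate
22 | 3-methoxy-4-(methoxycarbonyl)-5-methylphenyl (2E)-3-[4-oxo-2-(triisopropylsilyloxy)cyclobut-2-en-1-yl]but-2-enoate | COC(=O)c1c(C)cc(OC(=O)/C=C(\C)C2C(=O)C=C2O[Si](C(C)C)(C(C)C)C(C)C)cc1OC | intermediate
23 | 3-methoxy-4-(methoxycarbonyl)-5-methylphenyl (2E,4E)-3-methyl-7-oxo-5-(triisopropylsilyloxy)hepta-2,4,6-trienoate | COC(=O)c1c(C)cc(OC(=O)/C=C(\C)/C=C(O[Si](C(C)C)(C(C)C)C(C)C)\C=C=O)cc1OC | intermediate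
24 | methyl 4-{[2-hydroxy-6-methyl-4-(triisopropylsilyloxy)benzoyl]oxy}-2-methoxy-6-methylbenzoate | COC(=O)c1c(C)cc(OC(=O)c2c(C)cc(O[Si](C(C)C)(C(C)C)C(C)C)cc2O)cc1OC | intermediate
25 | methyl 4-[(2,4-dihydroxy-6-methylbenzoyl)oxy]-2-methoxy-6-methylbenzoate | COC(=O)c1c(C)cc(OC(=O)c2c(C)cc(O)cc2O)cc1OC | intermediate
26 | methyl 2,4-bis(benzyloxy)-6-methylbenzoate | COC(=O)c1c(C)cc(OCc2ccccc2)cc1OCc1ccccc1 | intermediate
27 | 2,4-bis(benzyloxy)-6-methylbenzoic acid | OC(=O)c1c(C)cc(OCc2ccccc2)cc1OCc1ccccc1 | intermediate
28 | methyl 4-[(4-{[2,4-bis(benzyloxy)-6-methylbenzoyl]oxy}-2-hydroxy-6-methylbenzoyl)oxy]-2-methoxy-6-methylbenzoate | COC(=O)c1c(C)cc(OC(=O)c2c(C)cc(OC(=O)c3c(C)cc(OCc4ccccc4)cc3OCc3ccccc3)cc2O)cc1OC | intermediate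
29 | methyl 4-({4-[(2,4-dihydroxy-6-methylbenzoyl)oxy]-2-hydroxy-6-methylbenzoyl}oxy)-2-methoxy-6-methylbenzoate | COC(=O)c1c(C)cc(OC(=O)c2c(C)cc(OC(=O)c3c(C)cc(O)cc3O)cc2O)cc1OC | target

**Step count**
Total: 16 steps. Longest linear sequence: 11 steps (steps 1–6, 10, 11, 12, 15, 16). Steps 7–9 and steps 13–14 are side branches.

**Steps most likely to fail**

Step 11. The aryl ester may undergo photo-Fries acyl migration under irradiation. Light-induced E to Z isomerisation of the enoate may be followed by oxa-6-pi closure of the vinylketene onto the ester carbonyl, giving a pyranone. Ketene intermediates may also acylate the product phenol. The fallback gives up the annulation and builds the ring A–ring B ester by classical depside coupling. It sets out from 4: esterification with 27 (DCC, DMAP, CH2Cl2) should give methyl 4-{[2,4-bis(benzyloxy)-6-methylbenzoyl]oxy}-2-methoxy-6-methylbenzoate F1, and hydrogenolysis of F1 (H2, 10% Pd/C, EtOAc) should give 25, where the route is rejoined before step 15.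

Step 10. The lithium enolate may add to the aryl ester or to the doubly activated alkene of a second molecule (Claisen or Michael pathways). The aryl ester may also be hydrolysed during the amine/water stage. The fallback avoids the strong base and sets out from 10. Soft enolisation (Me3SiOSO2CF3, Et3N, CH2Cl2, 0 °C) should give 3-methoxy-4-(methoxycarbonyl)-5-methylphenyl (2E)-3-methyl-4-[(trimethylsilyl)oxy]penta-2,4-dienoate F2. Bromination with N-bromosuccinimide (THF, 0 °C) should give 3-methoxy-4-(methoxycarbonyl)-5-methylphenyl (2E)-5-bromo-3-methyl-4-oxopent-2-enoate F3. Treatment of F3 with N,N'-ditosylhydrazine and DBU (THF, 0 °C) should form the diazo ketone by N-alkylation and twofold loss of sulfinate, returning to the route at 20.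

Step 9. The base may remove the proton next to bromine, after which silanolate is lost instead of bromide. The lithium alkynide may undergo intermolecular O-to-C silyl transfer. The volatile ynol ether may be lost by evaporation or hydrolysis on isolation. The fallback makes the C–O bond by oxidation of an acetylide instead of by elimination and sets out from 12. Acetylene in THF at −78 °C is lithiated with n-BuLi to lithium acetylide F4, which is oxidised with LiOOt-Bu (from t-BuOOH and LiN(SiMe3)2) to lithium ethynolate F5. O-silylation of F5 with 12 at −78 °C should give 18, where the route is rejoined.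

**Further compounds**
F1 | step 11 | methyl 4-{[2,4-bis(benzyloxy)-6-methylbenzoyl]oxy}-2-methoxy-6-methylbenzoate | COC(=O)c1c(C)cc(OC(=O)c2c(C)cc(OCc3ccccc3)cc2OCc2ccccc2)cc1OC
F2 | step 10 | 3-methoxy-4-(methoxycarbonyl)-5-methylphenyl (2E)-3-methyl-4-[(trimethylsilyl)oxy]penta-2,4-dienoate | COC(=O)c1c(C)cc(OC(=O)/C=C(\C)C(=C)O[Si](C)(C)C)cc1OC
F3 | step 10 | 3-methoxy-4-(methoxycarbonyl)-5-methylphenyl (2E)-5-bromo-3-methyl-4-oxopent-2-enoate | COC(=O)c1c(C)cc(OC(=O)/C=C(\C)C(=O)CBr)cc1OC
F4 | step 9 | lithium acetylide | [Li+].[C-]#C
F5 | step 9 | lithium ethynolate | [Li+].[O-]C#C
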